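## Retrosynthetic overview

- Target: (3S,6R)-8'-apo-ε-carotene-3,8'-diol (3-OH cis to the polyene on the ring, all-E). The C8' alcohol comes from ester 20 by hydride reduction.
- C11=C12 by Horner–Wadsworth–Emmons (HWE) olefination of ring C15 phosphonate 11 with C15 aldehyde ester 18. 18 comes from C10 dialdehyde 16 and C5 phosphonate 15 (C11'=C12').
- C3 carbinol: ketone 8 → trans alcohol 9 (bulky hydride) → Mitsunobu inversion → cis alcohol 11.
- C6–C7 bond and the C6 stereocentre: new enantioselective palladium-catalysed γ-alkenylation of silyl dienol ether 2 with bromodiene phosphonate 7 (made from enynol 3).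
- Rings: the single carbocycle is not built in the route; it is bought as β-isophorone 1 and keeps its skeleton throughout.

Assumption: β-isophorone 1 is bought (it is also obtained in one operation by base-catalysed deconjugation and distillation of isophorone).
Assumption: the (R)-ligand in step 5 is taken to give (R)-8; if the first experiment shows the opposite sense, the (S)-ligand is used and nothing else changes.

## Route

Step 1
Reactants: 1 β-isophorone (3,5,5-trimethylcyclohex-3-en-1-one)
Product: 2 trimethyl[(3,5,5-trimethylcyclohexa-1,3-dien-1-yl)oxy]silane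
Conditions: Me3SiOTf (1.2 equiv), Et3N (1.5 equiv), Et2O, 0 °C
Reagents that add atoms: trimethylsilyl trifluoromethanesulfonate, C[Si](C)(C)OS(=O)(=O)C(F)(F)F
Why: Soft enolisation (silyl enol ether formation) removes the most acidic proton, the doubly activated C2–H between carbonyl and alkene, so the linear endocyclic 1-silyloxy-1,3-diene forms as a single regioisomer and no stereocentre is involved.

Step 2
Reactants: 3 (2E)-3-methylpent-2-en-4-yn-1-ol
Product: 4 (3E)-5-bromo-3-methylpent-3-en-1-yne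
Conditions: PBr3 (0.4 equiv), pyridine (cat.), Et2O, −10 to 0 °C
Reagents that add atoms: phosphorus tribromide, BrP(Br)Br
Why: Conversion of a primary allylic alcohol into the bromide by PBr3 (SN2 on the bromophosphite ester) leaves the alkyne and the E-alkene untouched.

Step 3
Reactants: 4 (3E)-5-bromo-3-methylpent-3-en-1-yne
Product: 5 diethyl [(2E)-3-methylpent-2-en-4-yn-1-yl]phosphonate
Conditions: P(OEt)3 (1.3 equiv), neat, 100 °C
Reagents that add atoms: triethyl phosphite, CCOP(OCC)OCC
Why: Michaelis–Arbuzov reaction: SN2 attack of the phosphite on the unhindered primary allylic bromide and dealkylation by bromide give the phosphonate with the E-alkene retained.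

Step 4
Reactants: 5 diethyl [(2E)-3-methylpent-2-en-4-yn-1-yl]phosphonate
Product: 7 diethyl [(2E,4E)-5-bromo-3-methylpenta-2,4-dien-1-yl]phosphonate, via alkenylzirconocene chloride 6 (not isolated)
Conditions: Cp2Zr(H)Cl (1.3 equiv), THF, rt, dark; then NBS (1.3 equiv), 0 °C
Reagents that add atoms: N-bromosuccinimide, O=C1CCC(=O)N1Br; zirconocene chloride hydride Cp2Zr(H)Cl (in 6 only), [H][Zr](Cl)([CH]1C=CC=C1)[CH]1C=CC=C1
Why: Hydrozirconation of the terminal alkyne is a syn addition that puts zirconium on the terminal carbon, and bromodezirconation with NBS proceeds with retention, so the new C=C is E while the trisubstituted alkene and the phosphonate are spectators.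

Step 5
Reactants: 2 trimethyl[(3,5,5-trimethylcyclohexa-1,3-dien-1-yl)oxy]silane (1.5 equiv); 7 diethyl [(2E,4E)-5-bromo-3-methylpenta-2,4-dien-1-yl]phosphonate
Product: 8 diethyl {(2E,4E)-3-methyl-5-[(1R)-2,6,6-trimethyl-4-oxocyclohex-2-en-1-yl]penta-2,4-dien-1-yl}phosphonate
Conditions: Pd(dba)2 (5 mol %), (R)-2-(di-tert-butylphosphino)-2'-(dimethylamino)-1,1'-binaphthyl (6 mol %), ZnF2 (0.6 equiv), DMF, 50 °C
Reagents that add atoms: none
Why: Proposed new method: an enantioselective palladium-catalysed γ-alkenylation of a silyl dienol ether, in which zerovalent palladium inserts into the C–Br bond of 7 with retention of the E geometry, fluoride from ZnF2 cleaves the O–Si bond and hands the dienolate to divalent palladium, the alkenylpalladium dienolate equilibrates between O-bound, η3 and η1-C(γ) forms, and C–C reductive elimination at the γ-terminus (favoured because it gives the conjugated enone, and feasible next to CMe2 because enolate couplings of this kind already build quaternary carbons) from the diastereomeric η1-C(γ) complex preferred in the pocket of the bulky P,N-binaphthyl ligand fixes C6 as R under almost neutral conditions that do not epimerise the γ-stereocentre; the closest known reaction types are the palladium-catalysed γ-arylation of silyl dienolates with aryl bromides under ZnF2 activation and the palladium-catalysed asymmetric α-alkenylation of ketone enolates with alkenyl bromides.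

Step 6
Reactants: 8 diethyl {(2E,4E)-3-methyl-5-[(1R)-2,6,6-trimethyl-4-oxocyclohex-2-en-1-yl]penta-2,4-dien-1-yl}phosphonate
Product: 9 diethyl {(2E,4E)-5-[(1R,4R)-4-hydroxy-2,6,6-trimethylcyclohex-2-en-1-yl]-3-methylpenta-2,4-dien-1-yl}phosphonate
Conditions: LiBH(s-Bu)3 (1.2 equiv), THF, −78 °C; then H2O
Reagents that add atoms: none
Why: Substrate-controlled 1,2-reduction of the β,β-disubstituted enone by a bulky trialkylborohydride: hydride adds to the carbonyl face opposite the axial C1 methyl group of the half-chair in which the C6 side chain is pseudo-axial, that is syn to the side chain, which is expected to place the new C3 hydroxyl trans to it (3R), as recalled (not verified) for bulky-hydride reduction of 3-oxo-ε-ring ketones.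

Step 7
Reactants: 9 diethyl {(2E,4E)-5-[(1R,4R)-4-hydroxy-2,6,6-trimethylcyclohex-2-en-1-yl]-3-methylpenta-2,4-dien-1-yl}phosphonate
Product: 10 (1S,4R)-4-[(1E,3E)-5-(diethoxyphosphoryl)-3-methylpenta-1,3-dien-1-yl]-3,5,5-trimethylcyclohex-2-en-1-yl 4-nitrobenzoate
Conditions: 4-O2NC6H4CO2H (1.5 equiv), PPh3 (1.5 equiv), DIAD (1.5 equiv, added last, slowly), toluene, 0 °C to rt
Reagents that add atoms: 4-nitrobenzoic acid, OC(=O)c1ccc(cc1)[N+](=O)[O-]
Why: Mitsunobu reaction: SN2 displacement of the oxyphosphonium leaving group by 4-nitrobenzoate inverts C3 from R to S (oxygen now cis to the side chain), and the methyl group on C5 disfavours the competing SN2' path.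

Step 8
Reactants: 10 (1S,4R)-4-[(1E,3E)-5-(diethoxyphosphoryl)-3-methylpenta-1,3-dien-1-yl]-3,5,5-trimethylcyclohex-2-en-1-yl 4-nitrobenzoate
Product: 11 diethyl {(2E,4E)-5-[(1R,4S)-4-hydroxy-2,6,6-trimethylcyclohex-2-en-1-yl]-3-methylpenta-2,4-dien-1-yl}phosphonate
Conditions: K2CO3 (0.2 equiv), MeOH, rt
Reagents that add atoms: none
Why: Base-catalysed transesterification (methanolysis) of the activated aryl ester cleaves the acyl–oxygen bond, so the C3 configuration set in step 7 is kept and the phosphonate is untouched.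

Step 9
Reactants: 12 chloroacetaldehyde (50 % aqueous solution); 13 ethyl 2-(triphenyl-λ5-phosphanylidene)propanoate
Product: 14 ethyl (2E)-4-chloro-2-methylbut-2-enoate
Conditions: CH2Cl2/H2O, rt
Reagents that add atoms: none
Why: Wittig olefination with a stabilised ylide gives the E-trisubstituted enoate selectively, and the ylide is neither basic nor nucleophilic enough to displace the chloride.

Step 10
Reactants: 14 ethyl (2E)-4-chloro-2-methylbut-2-enoate
Product: 15 ethyl (2E)-4-(diethoxyphosphoryl)-2-methylbut-2-enoate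
Conditions: P(OEt)3 (1.5 equiv), NaI (cat.), neat, 150 °C
Reagents that add atoms: triethyl phosphite, CCOP(OCC)OCC
Why: Iodide-catalysed Michaelis–Arbuzov reaction of the primary allylic chloride gives the C5 phosphonate without moving the E double bond.

Step 11
Reactants: 15 ethyl (2E)-4-(diethoxyphosphoryl)-2-methylbut-2-enoate; 16 (2E,4E,6E)-2,7-dimethylocta-2,4,6-trienedial (3 equiv)
Product: 18 ethyl (2E,4E,6E,8E,10E)-2,6,11-trimethyl-12-oxododeca-2,4,6,8,10-pentaenoate, via lithiated phosphonate 17 (not isolated)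
Conditions: LiN(SiMe3)2 (1.0 equiv), THF, −78 °C; then added slowly to 16, −78 to 0 °C
Reagents that add atoms: lithium bis(trimethylsilyl)amide (in 17 only), [Li+].C[Si](C)(C)[N-][Si](C)(C)C
Why: Horner–Wadsworth–Emmons olefination with a stabilised allylic phosphonate anion is E-selective, and slow addition to a threefold excess of the symmetrical dialdehyde limits the reaction to one aldehyde group.

Step 12
Reactants: 11 diethyl {(2E,4E)-5-[(1R,4S)-4-hydroxy-2,6,6-trimethylcyclohex-2-en-1-yl]-3-methylpenta-2,4-dien-1-yl}phosphonate; 18 ethyl (2E,4E,6E,8E,10E)-2,6,11-trimethyl-12-oxododeca-2,4,6,8,10-pentaenoate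
Product: 20 ethyl (2E,4E,6E,8E,10E,12E,14E,16E)-17-[(1R,4S)-4-hydroxy-2,6,6-trimethylcyclohex-2-en-1-yl]-2,6,11,15-tetramethylheptadeca-2,4,6,8,10,12,14,16-octaenoate, via dilithiated phosphonate 19 (not isolated)
Conditions: LiN(SiMe3)2 (2.1 equiv), THF, −78 °C; then 18, −78 to 0 °C; Ar, dim light
Reagents that add atoms: lithium bis(trimethylsilyl)amide (in 19 only), [Li+].C[Si](C)(C)[N-][Si](C)(C)C
Why: Horner–Wadsworth–Emmons olefination: the allylic phosphonate carbanion (the lithium alkoxide at C3 is a spectator) adds to the aldehyde of 18 in preference to its ester and eliminates phosphate to give mainly the 11E double bond, and 11 has no base-labile stereocentre.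

Step 13
Reactants: 20 ethyl (2E,4E,6E,8E,10E,12E,14E,16E)-17-[(1R,4S)-4-hydroxy-2,6,6-trimethylcyclohex-2-en-1-yl]-2,6,11,15-tetramethylheptadeca-2,4,6,8,10,12,14,16-octaenoate
Product: 21 (2E,4E,6E,8E,10E,12E,14E,16E)-17-[(1R,4S)-4-hydroxy-2,6,6-trimethylcyclohex-2-en-1-yl]-2,6,11,15-tetramethylheptadeca-2,4,6,8,10,12,14,16-octaen-1-ol (the target)
Conditions: i-Bu2AlH (4 equiv), CH2Cl2, −78 °C; then MeOH, aq. KNaC4H4O6
Reagents that add atoms: none
Why: i-Bu2AlH reduces the conjugated ester by 1,2-hydride addition to the allylic alcohol at low temperature without conjugate reduction or any change at the stereocentres, which completes the target.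

## Compound list

1 | β-isophorone (3,5,5-trimethylcyclohex-3-en-1-one) | CC1=CC(C)(C)CC(=O)C1 | starting material
2 | trimethyl[(3,5,5-trimethylcyclohexa-1,3-dien-1-yl)oxy]silane | CC1=CC(C)(C)CC(O[Si](C)(C)C)=C1 | intermediate
3 | (2E)-3-methylpent-2-en-4-yn-1-ol | C#C/C(C)=C/CO | starting material
4 | (3E)-5-bromo-3-methylpent-3-en-1-yne | C#C/C(C)=C/CBr | intermediate
5 | diethyl [(2E)-3-methylpent-2-en-4-yn-1-yl]phosphonate | C#C/C(C)=C/CP(=O)(OCC)OCC | intermediate
6 | chlorobis(cyclopentadienyl)[(1E,3E)-5-(diethoxyphosphoryl)-3-methylpenta-1,3-dien-1-yl]zirconium (cyclopentadienyl rings drawn σ-bonded) | CCOP(=O)(OCC)C/C=C(C)/C=C/[Zr](Cl)([CH]1C=CC=C1)[CH]1C=CC=C1 | intermediate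
7 | diethyl [(2E,4E)-5-bromo-3-methylpenta-2,4-dien-1-yl]phosphonate | CCOP(=O)(OCC)C/C=C(C)/C=C/Br | intermediate
8 | diethyl {(2E,4E)-3-methyl-5-[(1R)-2,6,6-trimethyl-4-oxocyclohex-2-en-1-yl]penta-2,4-dien-1-yl}phosphonate | CC1=CC(=O)CC(C)(C)[C@H]1/C=C/C(C)=C/CP(=O)(OCC)OCC | intermediate
9 | diethyl {(2E,4E)-5-[(1R,4R)-4-hydroxy-2,6,6-trimethylcyclohex-2-en-1-yl]-3-methylpenta-2,4-dien-1-yl}phosphonate | CC1=C[C@H](O)CC(C)(C)[C@H]1/C=C/C(C)=C/CP(=O)(OCC)OCC | intermediate
10 | (1S,4R)-4-[(1E,3E)-5-(diethoxyphosphoryl)-3-methylpenta-1,3-dien-1-yl]-3,5,5-trimethylcyclohex-2-en-1-yl 4-nitrobenzoate | CC1=C[C@@H](OC(=O)c2ccc(cc2)[N+](=O)[O-])CC(C)(C)[C@H]1/C=C/C(C)=C/CP(=O)(OCC)OCC | intermediate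
11 | diethyl {(2E,4E)-5-[(1R,4S)-4-hydroxy-2,6,6-trimethylcyclohex-2-en-1-yl]-3-methylpenta-2,4-dien-1-yl}phosphonate | CC1=C[C@@H](O)CC(C)(C)[C@H]1/C=C/C(C)=C/CP(=O)(OCC)OCC | intermediate
12 | chloroacetaldehyde | ClCC=O | starting material
13 | ethyl 2-(triphenyl-λ5-phosphanylidene)propanoate | CCOC(=O)C(C)=P(c1ccccc1)(c1ccccc1)c1ccccc1 | starting material
14 | ethyl (2E)-4-chloro-2-methylbut-2-enoate | CCOC(=O)/C(C)=C/CCl | intermediate
15 | ethyl (2E)-4-(diethoxyphosphoryl)-2-methylbut-2-enoate | CCOC(=O)/C(C)=C/CP(=O)(OCC)OCC | intermediate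
16 | (2E,4E,6E)-2,7-dimethylocta-2,4,6-trienedial | O=C/C(C)=C/C=C/C=C(C)/C=O | starting material
17 | lithium salt of 15 (carbanion at C4) | [Li+].CCOC(=O)/C(C)=C/[CH-]P(=O)(OCC)OCC | intermediate
18 | ethyl (2E,4E,6E,8E,10E)-2,6,11-trimethyl-12-oxododeca-2,4,6,8,10-pentaenoate | CCOC(=O)/C(C)=C/C=C/C(C)=C/C=C/C=C(C)/C=O | intermediate
19 | dilithium salt of 11 (alkoxide at C3, carbanion next to phosphorus) | [Li+].[Li+].CC1=C[C@@H]([O-])CC(C)(C)[C@H]1/C=C/C(C)=C/[CH-]P(=O)(OCC)OCC | intermediate
20 | ethyl (2E,4E,6E,8E,10E,12E,14E,16E)-17-[(1R,4S)-4-hydroxy-2,6,6-trimethylcyclohex-2-en-1-yl]-2,6,11,15-tetramethylheptadeca-2,4,6,8,10,12,14,16-octaenoate | CC1=C[C@@H](O)CC(C)(C)[C@H]1/C=C/C(C)=C/C=C/C(C)=C/C=C/C=C(C)/C=C/C=C(\C)C(=O)OCC | intermediate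
21 | (2E,4E,6E,8E,10E,12E,14E,16E)-17-[(1R,4S)-4-hydroxy-2,6,6-trimethylcyclohex-2-en-1-yl]-2,6,11,15-tetramethylheptadeca-2,4,6,8,10,12,14,16-octaen-1-ol, i.e. (3S,6R)-8'-apo-ε-carotene-3,8'-diol | CC1=C[C@@H](O)CC(C)(C)[C@H]1/C=C/C(C)=C/C=C/C(C)=C/C=C/C=C(C)/C=C/C=C(\C)CO | target

## Step count and risks

Total step count: 13.
Longest linear sequence: 9 steps (3 → 4 → 5 → 7 → 8 → 9 → 10 → 11 → 20 → 21; steps 2, 3, 4, 5, 6, 7, 8, 12, 13).

The three steps most likely to fail:

**Step 5 (the proposed new coupling).** The γ-carbon of 2 is flanked by CMe2, so coupling at the α-carbon, simple protodesilylation of 2, or low enantioselectivity could defeat it. The fallback uses known chemistry only; it sets out from 18 and comes back at 20. It takes the ε-ring stereocentre from the chiral pool and reverses the polarity of the C11=C12 olefination. 18 is reduced at the aldehyde only (NaBH4, EtOH, 0 °C) to ethyl (2E,4E,6E,8E,10E)-12-hydroxy-2,6,11-trimethyldodeca-2,4,6,8,10-pentaenoate F1. With PPh3·HBr in MeOH, this gives [(2E,4E,6E,8E,10E)-12-ethoxy-2,7,11-trimethyl-12-oxododeca-2,4,6,8,10-pentaen-1-yl]triphenylphosphonium bromide F2. Separately, the natural enantiomer of α-ionone, (3E)-4-[(1R)-2,6,6-trimethylcyclohex-2-en-1-yl]but-3-en-2-one F3 (bought), is homologated with diethyl (cyanomethyl)phosphonate and NaH in THF to (2E,4E)-3-methyl-5-[(1R)-2,6,6-trimethylcyclohex-2-en-1-yl]penta-2,4-dienenitrile F4 (the 9Z isomer is removed by chromatography). F4 is oxidised at the ring allylic CH2 (t-BuOOH, aq. NaOCl, MeCN, 0 °C) to (2E,4E)-3-methyl-5-[(1R)-2,6,6-trimethyl-4-oxocyclohex-2-en-1-yl]penta-2,4-dienenitrile F5. Reduction (NaBH4, CeCl3·7H2O, MeOH, −20 °C) gives a separable mixture of the cis alcohol (2E,4E)-5-[(1R,4S)-4-hydroxy-2,6,6-trimethylcyclohex-2-en-1-yl]-3-methylpenta-2,4-dienenitrile F6 and its epimer (2E,4E)-5-[(1R,4R)-4-hydroxy-2,6,6-trimethylcyclohex-2-en-1-yl]-3-methylpenta-2,4-dienenitrile F7. The epimer is fed back into the cis alcohol by the aqueous-acid epimerisation described under step 7. i-Bu2AlH (CH2Cl2, −40 °C, then dilute acid) turns the cis nitrile into (2E,4E)-5-[(1R,4S)-4-hydroxy-2,6,6-trimethylcyclohex-2-en-1-yl]-3-methylpenta-2,4-dienal F8. Wittig condensation of this aldehyde with the phosphonium salt (NaOMe, MeOH/CH2Cl2, rt, then warming in EtOH to turn 11Z into 11E) gives 20.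

**Step 7 (Mitsunobu inversion at an allylic, β-branched carbinol).** Elimination to the ring diene, SN2' attack or incomplete inversion are possible. The step also presupposes that step 6 gave the trans alcohol; if step 6 gives 11 directly, steps 7 and 8 are dropped. The fallback sets out from 9 and comes back at 11 and replaces SN2 inversion by thermodynamic epimerisation. Dilute aqueous H2SO4 in THF at rt ionises the allylic C3–OH reversibly to the C3–C4–C5 allyl cation, and water returns to C3 from either face. The roughly 1:1 equilibrium mixture of 9 and 11 (the behaviour known for the 3-hydroxy-ε end group) is separated by chromatography and 9 is recycled. No new compound is made.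

**Step 12 (convergent HWE olefination of two sensitive polyenes).** The long aldehyde ester 18 is a weak electrophile, E/Z mixtures at C11=C12 and losses on handling are possible. The fallback sets out from 11 and comes back at 20 and builds the chain in the linear order C15 + C10 + C5. The dianion 19 of 11 is added to a threefold excess of 16 (THF, −78 to 0 °C) to give (2E,4E,6E,8E,10E,12E)-13-[(1R,4S)-4-hydroxy-2,6,6-trimethylcyclohex-2-en-1-yl]-2,7,11-trimethyltrideca-2,4,6,8,10,12-hexaenal F9. A second HWE reaction of this shorter, more electrophilic aldehyde with the anion 17 of 15 (THF, −78 to 0 °C) gives 20.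

Further compounds
F1 | step 5 | ethyl (2E,4E,6E,8E,10E)-12-hydroxy-2,6,11-trimethyldodeca-2,4,6,8,10-pentaenoate | CCOC(=O)/C(C)=C/C=C/C(C)=C/C=C/C=C(C)/CO
F2 | step 5 | [(2E,4E,6E,8E,10E)-12-ethoxy-2,7,11-trimethyl-12-oxododeca-2,4,6,8,10-pentaen-1-yl]triphenylphosphonium bromide | CCOC(=O)/C(C)=C/C=C/C(C)=C/C=C/C=C(C)/C[P+](c1ccccc1)(c1ccccc1)c1ccccc1.[Br-]
F3 | step 5 | (3E)-4-[(1R)-2,6,6-trimethylcyclohex-2-en-1-yl]but-3-en-2-one ((R)-α-ionone) | CC1=CCCC(C)(C)[C@H]1/C=C/C(C)=O
F4 | step 5 | (2E,4E)-3-methyl-5-[(1R)-2,6,6-trimethylcyclohex-2-en-1-yl]penta-2,4-dienenitrile | CC1=CCCC(C)(C)[C@H]1/C=C/C(C)=C/C#N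
F5 | step 5 | (2E,4E)-3-methyl-5-[(1R)-2,6,6-trimethyl-4-oxocyclohex-2-en-1-yl]penta-2,4-dienenitrile | CC1=CC(=O)CC(C)(C)[C@H]1/C=C/C(C)=C/C#N
F6 | step 5 | (2E,4E)-5-[(1R,4S)-4-hydroxy-2,6,6-trimethylcyclohex-2-en-1-yl]-3-methylpenta-2,4-dienenitrile | CC1=C[C@@H](O)CC(C)(C)[C@H]1/C=C/C(C)=C/C#N
F7 | step 5 | (2E,4E)-5-[(1R,4R)-4-hydroxy-2,6,6-trimethylcyclohex-2-en-1-yl]-3-methylpenta-2,4-dienenitrile | CC1=C[C@H](O)CC(C)(C)[C@H]1/C=C/C(C)=C/C#N
F8 | step 5 | (2E,4E)-5-[(1R,4S)-4-hydroxy-2,6,6-trimethylcyclohex-2-en-1-yl]-3-methylpenta-2,4-dienal | CC1=C[C@@H](O)CC(C)(C)[C@H]1/C=C/C(C)=C/C=O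
F0 | step 7 | none | none
F9 | step 12 | (2E,4E,6E,8E,10E,12E)-13-[(1R,4S)-4-hydroxy-2,6,6-trimethylcyclohex-2-en-1-yl]-2,7,11-trimethyltrideca-2,4,6,8,10,12-hexaenal | CC1=C[C@@H](O)CC(C)(C)[C@H]1/C=C/C(C)=C/C=C/C(C)=C/C=C/C=C(C)/C=O
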